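**Retrosynthetic overview**

1. Target 16 is (2R,3R)-7-O-prenyltaxifolin. The C3 hydroxyl is taken back to the (2S)-flavanone 11, by oxidation of its C3=C4 silyl enol ether on the face anti to ring B; O5, O3' and O4' are carried as TBS ethers.
2. Ring C of 11 is opened at C2–C3. The strategy rests on C2: it is a benzylic carbon that already carries O1, so in a simple ring A benzyl ether its C–H bonds are activated by both O1 and ring B and sit 1,6 to a carbene at C3. Diazoketone 10 gives 11 by enantioselective C–H insertion.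
3. Diazoketone 10 comes from methyl ketone 8 by detrifluoroacetylative diazo transfer. The O1–C2 bond is an ordinary ether bond, made by Mitsunobu coupling of phenol 3 with benzylic alcohol 6.
4. Rings A and B are bought as 1 and 4. Ring C is the only ring formed, in step 7.

Key step: step 7

Assumption: the route is written for the enantiomer of Rh2(PTTL)4 that favours the C2–H bond leading to the (2S)-flavanone.

**Route**

Step 1
Reactants: 1 2,4,6-trihydroxyacetophenone; 2 prenyl bromide (1-bromo-3-methylbut-2-ene)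
Product: 3 1-[2,6-dihydroxy-4-(3-methylbut-2-enyloxy)phenyl]ethanone
Conditions: K2CO3 (1.1 equiv), 2 (1.0 equiv), acetone, rt → 50 °C
Reagents that add atoms: none
Why: Williamson etherification; the 4-OH is the most acidic phenol and the only one not held in a hydrogen bond to the acetyl group, so with one equivalent of base and bromide O-alkylation should occur there.

Step 2
Reactants: 4 3,4-dihydroxybenzaldehyde
Product: 5 3,4-bis(tert-butyldimethylsilyloxy)benzaldehyde
Conditions: TBSCl (2.4 equiv), imidazole, DMF, rt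
Reagents that add atoms: tert-butyldimethylsilyl chloride (TBSCl), CC(C)(C)[Si](C)(C)Cl
Why: Standard imidazole-promoted silylation of both catechol hydroxyls; the silyl ethers keep ring B electron-rich and free of O–H bonds for the carbene step.

Step 3
Reactants: 5 3,4-bis(tert-butyldimethylsilyloxy)benzaldehyde
Product: 6 [3,4-bis(tert-butyldimethylsilyloxy)phenyl]methanol
Conditions: NaBH4, MeOH/THF, 0 °C; H2O work-up
Reagents that add atoms: none
Why: Borohydride reduction of an aryl aldehyde; the aryl silyl ethers should survive the short, cold reaction.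

Step 4
Reactants: 3 1-[2,6-dihydroxy-4-(3-methylbut-2-enyloxy)phenyl]ethanone; 6 [3,4-bis(tert-butyldimethylsilyloxy)phenyl]methanol
Product: 7 1-[2-{[3,4-bis(tert-butyldimethylsilyloxy)phenyl]methoxy}-6-hydroxy-4-(3-methylbut-2-enyloxy)phenyl]ethanone
Conditions: PPh3, DIAD, 6 (1.05 equiv), THF, 0 °C → rt
Reagents that add atoms: none
Why: Mitsunobu etherification forms the future O1–C2 bond under neutral conditions that spare the silyl ethers; the two phenols of 3 are equivalent, and after the first etherification the remaining one is locked in a hydrogen bond to the acetyl C=O, so the reaction should stop at the mono-ether.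

Step 5
Reactants: 7 1-[2-{[3,4-bis(tert-butyldimethylsilyloxy)phenyl]methoxy}-6-hydroxy-4-(3-methylbut-2-enyloxy)phenyl]ethanone
Product: 8 1-[2-{[3,4-bis(tert-butyldimethylsilyloxy)phenyl]methoxy}-6-(tert-butyldimethylsilyloxy)-4-(3-methylbut-2-enyloxy)phenyl]ethanone
Conditions: TBSCl, imidazole, DMAP (cat.), DMF, rt → 40 °C
Reagents that add atoms: tert-butyldimethylsilyl chloride (TBSCl), CC(C)(C)[Si](C)(C)Cl
Why: Silylation of the chelated phenol; it removes the O–H bond that would otherwise capture the carbene and puts on O5 a group with no C–H bond within reach of C3.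

Step 6
Reactants: 8 1-[2-{[3,4-bis(tert-butyldimethylsilyloxy)phenyl]methoxy}-6-(tert-butyldimethylsilyloxy)-4-(3-methylbut-2-enyloxy)phenyl]ethanone
Product: 10 1-[2-{[3,4-bis(tert-butyldimethylsilyloxy)phenyl]methoxy}-6-(tert-butyldimethylsilyloxy)-4-(3-methylbut-2-enyloxy)phenyl]-2-diazoethan-1-one, via trifluoromethyl β-diketone 9 (not isolated)
Conditions: LiN(SiMe3)2, THF, −78 °C; CF3CO2CH2CF3, −78 °C; cold dilute aq. HCl work-up; then MsN3, Et3N, H2O (1 equiv), MeCN, rt
Reagents that add atoms: methanesulfonyl azide (MsN3), CS(=O)(=O)N=[N+]=[N-]; 2,2,2-trifluoroethyl trifluoroacetate, O=C(OCC(F)(F)F)C(F)(F)F (its CF3CO group is present only in 9)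
Why: Danheiser detrifluoroacetylative diazo transfer; Claisen trifluoroacetylation of the kinetic lithium enolate activates the methyl group, and Regitz diazo transfer to the 1,3-diketone is followed by loss of the trifluoroacetyl group as the N-acyl sulfonamide, leaving the terminal α-diazoketone.

Step 7
Reactants: 10 1-[2-{[3,4-bis(tert-butyldimethylsilyloxy)phenyl]methoxy}-6-(tert-butyldimethylsilyloxy)-4-(3-methylbut-2-enyloxy)phenyl]-2-diazoethan-1-one
Product: 11 (2S)-2-[3,4-bis(tert-butyldimethylsilyloxy)phenyl]-5-(tert-butyldimethylsilyloxy)-7-(3-methylbut-2-enyloxy)-2,3-dihydro-4H-chromen-4-one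
Conditions: Rh2(PTTL)4 (dirhodium tetrakis[N-phthaloyl-tert-leucinate], 2 mol %) of the handedness that gives the (2S) product, CH2Cl2, 0 °C → rt, slow addition of 10 at high dilution
Reagents that add atoms: none
Why: The dirhodium carboxylate adds to the diazo carbon and expels N2, and the resulting electrophilic rhodium carbene at C3 inserts into a benzylic C2–H bond of the ring A benzyl ether through a concerted, asynchronous three-centre transition state with hydride-like C–H cleavage. The closest known reaction type is the enantioselective intramolecular C–H insertion of 2-alkoxyaryl α-diazoketones to 2-substituted chroman-4-ones under chiral dirhodium carboxylate catalysis. Ring C closes by 1,6-insertion, the new C2–C3 bond completing the six-membered pyranone; this mode can compete with the usual five-membered closure because the only C–H bonds in reach are those on C2, where developing positive charge is stabilised by O1 and by the bis-silyloxyphenyl ring. The C2 stereocentre is set by the catalyst, whose N-phthaloyl-tert-leucinate ligands distinguish the two enantiotopic C2 hydrogens to give the (2S)-flavanone. The step needs chemoselectivity for insertion over attack of O1 on the carbene (oxonium ylide, then 1,2-benzyl shift to a benzofuranone): O1 is a weakly basic aryl ether oxygen and the bulky carboxylate ligands disfavour the crowded ylide, the O5 silyl ether offers no C–H bond in reach, the prenyl alkene para to the acyl group cannot reach C3, and slow addition in a non-aromatic solvent suppresses carbene dimerisation and solvent capture.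

Step 8
Reactants: 11 (2S)-2-[3,4-bis(tert-butyldimethylsilyloxy)phenyl]-5-(tert-butyldimethylsilyloxy)-7-(3-methylbut-2-enyloxy)-2,3-dihydro-4H-chromen-4-one
Product: 12 (2S)-2-[3,4-bis(tert-butyldimethylsilyloxy)phenyl]-5-(tert-butyldimethylsilyloxy)-7-(3-methylbut-2-enyloxy)-4-(trimethylsilyloxy)-2H-chromene
Conditions: TMSOTf, Et3N, CH2Cl2, −20 → 0 °C; non-aqueous work-up (pentane, filtration), used crude
Reagents that add atoms: trimethylsilyl trifluoromethanesulfonate (TMSOTf), C[Si](C)(C)OS(=O)(=O)C(F)(F)F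
Why: Soft enolisation (silyl triflate with amine base) gives the only possible enol ether, C3=C4, without a free metal enolate, so retro-oxa-Michael opening of ring C and loss of the C2 configuration should be avoided.

Step 9
Reactants: 12 (2S)-2-[3,4-bis(tert-butyldimethylsilyloxy)phenyl]-5-(tert-butyldimethylsilyloxy)-7-(3-methylbut-2-enyloxy)-4-(trimethylsilyloxy)-2H-chromene
Product: 15 (2R,3R)-2-[3,4-bis(tert-butyldimethylsilyloxy)phenyl]-5-(tert-butyldimethylsilyloxy)-3-hydroxy-7-(3-methylbut-2-enyloxy)-2,3-dihydro-4H-chromen-4-one, via silyloxy epoxide 13 (not isolated), via 3-O-trimethylsilyl ketone 14 (not isolated)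
Conditions: (±)-trans-2-(phenylsulfonyl)-3-phenyloxaziridine (1.5 equiv), acid-free CHCl3, rt; then aq. citric acid, THF, 0 °C
Reagents that add atoms: 2-(phenylsulfonyl)-3-phenyloxaziridine (Davis reagent), O=S(=O)(N1OC1c1ccccc1)c1ccccc1
Why: Rubottom-type oxidation with a Davis N-sulfonyloxaziridine; oxygen is delivered to the C3=C4 face opposite the C2 aryl group (substrate control), the silyloxy epoxide opens with silyl shift to O3 to give the 2,3-trans (2R,3R) ketone, and the neutral oxaziridine should react with the electron-rich enol ether far faster than with the prenyl alkene.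

Step 10
Reactants: 15 (2R,3R)-2-[3,4-bis(tert-butyldimethylsilyloxy)phenyl]-5-(tert-butyldimethylsilyloxy)-3-hydroxy-7-(3-methylbut-2-enyloxy)-2,3-dihydro-4H-chromen-4-one
Product: 16 (2R,3R)-2-(3,4-dihydroxyphenyl)-3,5-dihydroxy-7-(3-methylbut-2-enyloxy)-2,3-dihydro-4H-chromen-4-one (CNP0296402.1)
Conditions: Bu4NF (3.3 equiv), AcOH (3.5 equiv), THF, 0 °C, argon
Reagents that add atoms: none
Why: Fluoride cleavage of the three aryl silyl ethers; the acetic acid buffer keeps phenoxide concentration low, so base-induced opening of ring C, epimerisation at C2 or C3 and catechol autoxidation should not occur, and the prenyl ether is inert to fluoride.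

**Compound list**

1 | 2,4,6-trihydroxyacetophenone | CC(=O)c1c(O)cc(O)cc1O | starting material
2 | prenyl bromide (1-bromo-3-methylbut-2-ene) | CC(C)=CCBr | starting material
3 | 1-[2,6-dihydroxy-4-(3-methylbut-2-enyloxy)phenyl]ethanone | CC(=O)c1c(O)cc(OCC=C(C)C)cc1O | intermediate
4 | 3,4-dihydroxybenzaldehyde | O=Cc1ccc(O)c(O)c1 | starting material
5 | 3,4-bis(tert-butyldimethylsilyloxy)benzaldehyde | O=Cc1ccc(O[Si](C)(C)C(C)(C)C)c(O[Si](C)(C)C(C)(C)C)c1 | intermediate
6 | [3,4-bis(tert-butyldimethylsilyloxy)phenyl]methanol | OCc1ccc(O[Si](C)(C)C(C)(C)C)c(O[Si](C)(C)C(C)(C)C)c1 | intermediate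
7 | 1-[2-{[3,4-bis(tert-butyldimethylsilyloxy)phenyl]methoxy}-6-hydroxy-4-(3-methylbut-2-enyloxy)phenyl]ethanone | CC(=O)c1c(O)cc(OCC=C(C)C)cc1OCc1ccc(O[Si](C)(C)C(C)(C)C)c(O[Si](C)(C)C(C)(C)C)c1 | intermediate
8 | 1-[2-{[3,4-bis(tert-butyldimethylsilyloxy)phenyl]methoxy}-6-(tert-butyldimethylsilyloxy)-4-(3-methylbut-2-enyloxy)phenyl]ethanone | CC(=O)c1c(O[Si](C)(C)C(C)(C)C)cc(OCC=C(C)C)cc1OCc1ccc(O[Si](C)(C)C(C)(C)C)c(O[Si](C)(C)C(C)(C)C)c1 | intermediate
9 | 1-[2-{[3,4-bis(tert-butyldimethylsilyloxy)phenyl]methoxy}-6-(tert-butyldimethylsilyloxy)-4-(3-methylbut-2-enyloxy)phenyl]-4,4,4-trifluorobutane-1,3-dione | O=C(CC(=O)C(F)(F)F)c1c(O[Si](C)(C)C(C)(C)C)cc(OCC=C(C)C)cc1OCc1ccc(O[Si](C)(C)C(C)(C)C)c(O[Si](C)(C)C(C)(C)C)c1 | intermediate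
10 | 1-[2-{[3,4-bis(tert-butyldimethylsilyloxy)phenyl]methoxy}-6-(tert-butyldimethylsilyloxy)-4-(3-methylbut-2-enyloxy)phenyl]-2-diazoethan-1-one | CC(C)=CCOc1cc(O[Si](C)(C)C(C)(C)C)c(C(=O)C=[N+]=[N-])c(c1)OCc1ccc(O[Si](C)(C)C(C)(C)C)c(O[Si](C)(C)C(C)(C)C)c1 | intermediate
11 | (2S)-2-[3,4-bis(tert-butyldimethylsilyloxy)phenyl]-5-(tert-butyldimethylsilyloxy)-7-(3-methylbut-2-enyloxy)-2,3-dihydro-4H-chromen-4-one | CC(C)=CCOc1cc(O[Si](C)(C)C(C)(C)C)c2c(c1)O[C@H](c1ccc(O[Si](C)(C)C(C)(C)C)c(O[Si](C)(C)C(C)(C)C)c1)CC2=O | intermediate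
12 | (2S)-2-[3,4-bis(tert-butyldimethylsilyloxy)phenyl]-5-(tert-butyldimethylsilyloxy)-7-(3-methylbut-2-enyloxy)-4-(trimethylsilyloxy)-2H-chromene | CC(C)=CCOc1cc(O[Si](C)(C)C(C)(C)C)c2c(c1)O[C@H](c1ccc(O[Si](C)(C)C(C)(C)C)c(O[Si](C)(C)C(C)(C)C)c1)C=C2O[Si](C)(C)C | intermediate
13 | (2R,3R,4R)-3,4-epoxy-4-(trimethylsilyloxy) derivative of 12 (flavan numbering), oxirane oxygen trans to the C2 aryl group | CC(C)=CCOc1cc(O[Si](C)(C)C(C)(C)C)c2c(c1)O[C@H](c1ccc(O[Si](C)(C)C(C)(C)C)c(O[Si](C)(C)C(C)(C)C)c1)[C@H]3O[C@@]23O[Si](C)(C)C | intermediate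
14 | (2R,3R)-2-[3,4-bis(tert-butyldimethylsilyloxy)phenyl]-5-(tert-butyldimethylsilyloxy)-7-(3-methylbut-2-enyloxy)-3-(trimethylsilyloxy)-2,3-dihydro-4H-chromen-4-one | CC(C)=CCOc1cc(O[Si](C)(C)C(C)(C)C)c2c(c1)O[C@H](c1ccc(O[Si](C)(C)C(C)(C)C)c(O[Si](C)(C)C(C)(C)C)c1)[C@@H](O[Si](C)(C)C)C2=O | intermediate
15 | (2R,3R)-2-[3,4-bis(tert-butyldimethylsilyloxy)phenyl]-5-(tert-butyldimethylsilyloxy)-3-hydroxy-7-(3-methylbut-2-enyloxy)-2,3-dihydro-4H-chromen-4-one | CC(C)=CCOc1cc(O[Si](C)(C)C(C)(C)C)c2c(c1)O[C@H](c1ccc(O[Si](C)(C)C(C)(C)C)c(O[Si](C)(C)C(C)(C)C)c1)[C@@H](O)C2=O | intermediate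
16 | (2R,3R)-2-(3,4-dihydroxyphenyl)-3,5-dihydroxy-7-(3-methylbut-2-enyloxy)-2,3-dihydro-4H-chromen-4-one | CC(C)=CCOc1cc(O)c2c(c1)O[C@H](c1ccc(O)c(O)c1)[C@@H](O)C2=O | target

**Step count**

Total steps: 10. Longest linear sequence: 9 (steps 2 to 10, from 4); the ring A branch from 1 is 8 steps.

**Steps most likely to fail**

Step 7. The carbene may be captured by the O1 lone pair faster than it inserts (ylide formation followed by benzyl migration), or the two enantiotopic C2 hydrogens may be poorly distinguished. The fallback makes the C2–aryl bond instead, by asymmetric 1,4-arylation of a chromone. It sets out from 3 and comes back at 11.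
- Condensation of 3 with DMF dimethyl acetal in toluene should give the enaminone (E)-3-(dimethylamino)-1-[2,6-dihydroxy-4-(3-methylbut-2-enyloxy)phenyl]prop-2-en-1-one F1.
- Treatment with AcOH should cyclise it, with loss of dimethylamine, to 5-hydroxy-7-(3-methylbut-2-enyloxy)-4H-chromen-4-one F2.
- TBSCl and imidazole should then give 5-(tert-butyldimethylsilyloxy)-7-(3-methylbut-2-enyloxy)-4H-chromen-4-one F3.
- Purchased 4-bromobenzene-1,2-diol (Oc1ccc(Br)cc1O) is silylated to 4-bromo-1,2-bis(tert-butyldimethylsilyloxy)benzene F4.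
- Treatment of F4 with n-BuLi and B(OiPr)3, then mild hydrolysis, should give [3,4-bis(tert-butyldimethylsilyloxy)phenyl]boronic acid F5.
- The known enantioselective conjugate addition of arylboronic acids to chromones then joins F5 to C2 of F3: Pd(OCOCF3)2 with the tert-butyl pyridine-oxazoline ligand of the enantiomeric series that gives the (2S) product, NH4PF6 and water in 1,2-dichloroethane at 60 °C. This should give 11.

Step 6. C-trifluoroacetylation of the enolate of a 2,6-disubstituted aryl methyl ketone may be slow; the ortho silyl group may also migrate from the phenolic oxygen to the enolate oxygen, or be lost in the aqueous amine of the second stage. The fallback brings in the diazomethyl carbon by acylation of a diazomethane equivalent, with no enolate. It sets out from 2 and 6 and comes back at 10.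
- Purchased 2,4,6-trihydroxybenzaldehyde (O=Cc1c(O)cc(O)cc1O) is 4-O-prenylated with 2 (K2CO3, acetone) to 2,6-dihydroxy-4-(3-methylbut-2-enyloxy)benzaldehyde F6.
- Mitsunobu etherification with 6 (PPh3, DIAD) should give 2-{[3,4-bis(tert-butyldimethylsilyloxy)phenyl]methoxy}-6-hydroxy-4-(3-methylbut-2-enyloxy)benzaldehyde F7.
- Silylation (TBSCl, imidazole) should give the 6-(tert-butyldimethylsilyloxy) aldehyde F8.
- Pinnick oxidation (NaClO2, NaH2PO4, large excess of 2-methylbut-2-ene, t-BuOH/H2O) should give the benzoic acid F9.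
- 1-Chloro-N,N,2-trimethylprop-1-en-1-amine should convert F9 under neutral conditions into the benzoyl chloride F10.
- Trimethylsilyldiazomethane with Et3N in MeCN/THF at 0 °C should then give 10.

Step 9. The enol ether may hydrolyse back to the ketone before it is oxidised, oxidation may compete at the prenyl double bond at the temperature needed, or facial selectivity may be insufficient. The fallback is direct hydroxylation of the metal enolate at low temperature, in place of oxidation of a neutral enol ether. It sets out from 11, bypasses step 8, and comes back at 15.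
- KN(SiMe3)2 in THF at −78 °C generates the potassium enolate of 11, F11.
- F11 is oxidised at −78 °C by the same N-sulfonyloxaziridine, anti to the C2 aryl group, and quenched cold with AcOH. At this temperature the prenyl alkene is inert and the short enolate lifetime should limit ring opening.

**Further compounds**

F1 | step 7 | (E)-3-(dimethylamino)-1-[2,6-dihydroxy-4-(3-methylbut-2-enyloxy)phenyl]prop-2-en-1-one | CN(C)/C=C/C(=O)c1c(O)cc(OCC=C(C)C)cc1O
F2 | step 7 | 5-hydroxy-7-(3-methylbut-2-enyloxy)-4H-chromen-4-one | O=c1ccoc2cc(OCC=C(C)C)cc(O)c12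
F3 | step 7 | 5-(tert-butyldimethylsilyloxy)-7-(3-methylbut-2-enyloxy)-4H-chromen-4-one | O=c1ccoc2cc(OCC=C(C)C)cc(O[Si](C)(C)C(C)(C)C)c12
F4 | step 7 | 4-bromo-1,2-bis(tert-butyldimethylsilyloxy)benzene | Brc1ccc(O[Si](C)(C)C(C)(C)C)c(O[Si](C)(C)C(C)(C)C)c1
F5 | step 7 | [3,4-bis(tert-butyldimethylsilyloxy)phenyl]boronic acid | OB(O)c1ccc(O[Si](C)(C)C(C)(C)C)c(O[Si](C)(C)C(C)(C)C)c1
F6 | step 6 | 2,6-dihydroxy-4-(3-methylbut-2-enyloxy)benzaldehyde | O=Cc1c(O)cc(OCC=C(C)C)cc1O
F7 | step 6 | 2-{[3,4-bis(tert-butyldimethylsilyloxy)phenyl]methoxy}-6-hydroxy-4-(3-methylbut-2-enyloxy)benzaldehyde | O=Cc1c(O)cc(OCC=C(C)C)cc1OCc1ccc(O[Si](C)(C)C(C)(C)C)c(O[Si](C)(C)C(C)(C)C)c1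
F8 | step 6 | 2-{[3,4-bis(tert-butyldimethylsilyloxy)phenyl]methoxy}-6-(tert-butyldimethylsilyloxy)-4-(3-methylbut-2-enyloxy)benzaldehyde | O=Cc1c(O[Si](C)(C)C(C)(C)C)cc(OCC=C(C)C)cc1OCc1ccc(O[Si](C)(C)C(C)(C)C)c(O[Si](C)(C)C(C)(C)C)c1
F9 | step 6 | 2-{[3,4-bis(tert-butyldimethylsilyloxy)phenyl]methoxy}-6-(tert-butyldimethylsilyloxy)-4-(3-methylbut-2-enyloxy)benzoic acid | OC(=O)c1c(O[Si](C)(C)C(C)(C)C)cc(OCC=C(C)C)cc1OCc1ccc(O[Si](C)(C)C(C)(C)C)c(O[Si](C)(C)C(C)(C)C)c1
F10 | step 6 | 2-{[3,4-bis(tert-butyldimethylsilyloxy)phenyl]methoxy}-6-(tert-butyldimethylsilyloxy)-4-(3-methylbut-2-enyloxy)benzoyl chloride | ClC(=O)c1c(O[Si](C)(C)C(C)(C)C)cc(OCC=C(C)C)cc1OCc1ccc(O[Si](C)(C)C(C)(C)C)c(O[Si](C)(C)C(C)(C)C)c1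
F11 | step 9 | potassium (2S)-2-[3,4-bis(tert-butyldimethylsilyloxy)phenyl]-5-(tert-butyldimethylsilyloxy)-7-(3-methylbut-2-enyloxy)-2H-chromen-4-olate | CC(C)=CCOc1cc(O[Si](C)(C)C(C)(C)C)c2c(c1)O[C@H](c1ccc(O[Si](C)(C)C(C)(C)C)c(O[Si](C)(C)C(C)(C)C)c1)C=C2[O-].[K+]
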